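**Retrosynthetic overview**

1. Atom numbers follow the target SMILES: C1 (CHOAc), C2, C3 (C(CH3)OAc), C4, C5 (ring-fusion CH), C6, C7 (C=O), C8=C9, C10, C11, N12, C13, C14, C15, C16 (quaternary). Ring A is the cyclohexane C1–C5/C16, ring B the cyclopentanone C5–C8/C16, ring C the nine-membered azacycle.
2. The strategy rests on the saturated three-carbon bridge C13–C14–C15 that ties N12 to the angular carbon C16 in ring C. Cut between C13 and C14, it becomes an N-vinyl group on N12 and an allyl group on C16, so ring C is closed by enamide ring-closing metathesis and C13=C14 is then reduced.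
3. C8=C9 is carried through the ring closure as its aldol (C9–OH). In an open chain the alkylidene should turn C10 away from the crowded quaternary C16, whereas elimination inside ring C can only give the ring-cis, (E) enone.
4. The aldol comes from conjugate allylation at C16 of a ring A–B enone and addition of the C7–C8 enolate to an N-Boc-N-vinyl 3-aminopropanal. The enone comes from a Pauson–Khand reaction of a 1,7-enyne whose C3 is taken from (R)-mevalonolactone and whose C1 is set by asymmetric ynone reduction.
5. Ring order: A and B together (Pauson–Khand), then C (metathesis). Stereocentres: C3 (chiral pool), C1 (catalyst), C5 (cycloaddition), C16 (conjugate addition).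

Key step: step 16

Remark: the geometry argument for C8=C9 rests on allylic strain between C10 and the two groups flanking quaternary C16 (C1 and C15); the three starting materials are taken as purchased.

**Route**

Step 1
Reactants: 1 (R)-mevalonolactone
Product: 2 (4R)-4-methyl-4-(triethylsilyloxy)oxan-2-one
Conditions: Et3SiOSO2CF3, 2,6-lutidine, CH2Cl2, −78 to 0 °C
Reagents that add atoms: triethylsilyl trifluoromethanesulfonate, CC[Si](CC)(CC)OS(=O)(=O)C(F)(F)F
Why: Silylation of the tertiary alcohol with a silyl triflate and a hindered pyridine base (silyl ether protection) should leave the lactone untouched; the C3 stereocentre is taken unchanged from the chiral pool.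

Step 2
Reactants: 2 (4R)-4-methyl-4-(triethylsilyloxy)oxan-2-one
Product: 3 (4R)-4-methyl-4-(triethylsilyloxy)oxan-2-ol (lactol, both anomers)
Conditions: i-Bu2AlH, CH2Cl2, −78 °C; aq potassium sodium tartrate
Reagents that add atoms: none
Why: Partial reduction of the lactone with i-Bu2AlH stops at the lactol because the tetrahedral aluminium hemiacetal is stable at −78 °C.

Step 3
Reactants: 3 lactol
Product: 4 (3S)-3-methyl-3-(triethylsilyloxy)hex-5-en-1-ol
Conditions: Ph3PCH3Br, n-BuLi, THF, 0 °C; then 3, −78 to 0 °C
Reagents that add atoms: methyltriphenylphosphonium bromide, C[P+](c1ccccc1)(c1ccccc1)c1ccccc1.[Br-]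
Why: Wittig methylenation of the hydroxy aldehyde in equilibrium with the lactol turns the former lactone carbon into C5 of the terminal alkene C5=C6, and the lithium counter-ion together with the low temperature should keep the tertiary silyl group from migrating to the freed primary alkoxide.

Step 4
Reactants: 4 (3S)-3-methyl-3-(triethylsilyloxy)hex-5-en-1-ol
Product: 5 (3S)-3-methyl-3-(triethylsilyloxy)hex-5-enal
Conditions: Dess–Martin periodinane, NaHCO3, CH2Cl2, 0 °C to rt
Reagents that add atoms: none
Why: Dess–Martin oxidation converts the primary alcohol into the aldehyde (the future C1) under buffered, non-basic conditions, so that the β-silyloxy group is not eliminated.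

Step 5
Reactants: 5 (3S)-3-methyl-3-(triethylsilyloxy)hex-5-enal
Product: 6 (5S)-5-methyl-5-(triethylsilyloxy)-1-(trimethylsilyl)oct-7-en-1-yn-3-ol (both epimers at the carbinol carbon, the future C1)
Conditions: LiC≡CSiMe3, THF, −78 °C; then H2O
Reagents that add atoms: lithium (trimethylsilyl)acetylide, [Li]C#C[Si](C)(C)C
Why: Nucleophilic 1,2-addition of the lithium acetylide to the aldehyde forms the C1–C16 bond, and the mixture of C1 epimers is carried on because step 6 removes this stereocentre.

Step 6
Reactants: 6 propargylic alcohols
Product: 7 (5S)-5-methyl-5-(triethylsilyloxy)-1-(trimethylsilyl)oct-7-en-1-yn-3-one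
Conditions: Dess–Martin periodinane, NaHCO3, CH2Cl2, 0 °C to rt
Reagents that add atoms: none
Why: Dess–Martin oxidation of the propargylic alcohol gives the alkynyl ketone on which C1 can be set by a catalyst.

Step 7
Reactants: 7 alkynyl ketone
Product: 8 (3S,5S)-5-methyl-5-(triethylsilyloxy)-1-(trimethylsilyl)oct-7-en-1-yn-3-ol
Conditions: Ru[(S,S)-TsNCHPhCHPhNH](η6-p-cymene) (2 mol %), i-PrOH, rt
Reagents that add atoms: none
Why: Noyori asymmetric transfer hydrogenation of the alkynyl ketone: the (S,S)-diamine ligand directs hydride so that the alkynyl group takes the place of the aryl group of an aryl ketone and the (S)-propargylic alcohol should result, C1 being set by the catalyst independently of C3 (syn-1,3 relation of the two oxygens).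

Step 8
Reactants: 8 (3S,5S)-propargylic alcohol
Product: 9 (3S,5S)-5-methyl-5-(triethylsilyloxy)oct-7-en-1-yn-3-ol
Conditions: K2CO3, MeOH, rt
Reagents that add atoms: none
Why: Carbonate-catalysed methanolysis cleaves only the alkynyl C–Si bond, since the hindered tertiary triethylsilyl ether should be stable to K2CO3 in methanol at room temperature.

Step 9
Reactants: 9 terminal alkyne
Product: 10 (3S,5S)-5-methyl-3,5-bis(triethylsilyloxy)oct-7-en-1-yne
Conditions: Et3SiCl, imidazole, DMF, rt
Reagents that add atoms: chlorotriethylsilane, CC[Si](Cl)(CC)CC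
Why: Silylation of the secondary propargylic alcohol with the silyl chloride and imidazole (silyl ether protection) gives two bulky ether groups, which later bias the chair of the forming ring A.

Step 10
Reactants: 10 enyne
Product: 12 (4S,6S,7aS)-6-methyl-4,6-bis(triethylsilyloxy)-1,4,5,6,7,7a-hexahydro-2H-inden-2-one (ring A–B enone), via alkyne–hexacarbonyldicobalt complex 11 (not isolated)
Conditions: Co2(CO)8, CH2Cl2, rt; then N-methylmorpholine N-oxide, 0 °C to rt
Reagents that add atoms: dicobalt octacarbonyl, O=C=[Co](=C=O)(=C=O)(=C=O)[Co](=C=O)(=C=O)(=C=O)=C=O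
Why: Pauson–Khand [2+2+1] cycloaddition of the alkyne–Co2(CO)6 complex with the tethered alkene and CO (N-oxide promoted) builds rings A and B at once, and C5 should be set in the alkene insertion through the chair in which the two syn-disposed silyloxy groups at C1 and C3 and the forming C5–C6 bond are all equatorial (only the C3 methyl axial), which places H5 cis to H1.

Step 11
Reactants: 12 ring A–B enone
Product: 13 (3aS,4S,6S,7aS)-3a-allyl-6-methyl-4,6-bis(triethylsilyloxy)-2-(trimethylsilyloxy)-3a,4,5,6,7,7a-hexahydro-1H-indene (C7–C8 silyl enol ether)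
Conditions: allylMgBr, CuBr·SMe2, Me3SiCl, THF, −78 °C; Et3N, pentane, aq NaHCO3
Reagents that add atoms: allylmagnesium bromide, C=CC[Mg]Br; chlorotrimethylsilane, C[Si](C)(C)Cl
Why: Conjugate addition of an allylcopper reagent in the presence of Me3SiCl creates quaternary C16 and traps the enolate regiospecifically as the C7–C8 silyl enol ether; allyl should enter on the face of H5 and opposite the C1 silyloxy group, giving the cis-fused hydrindane.

Step 12
Reactants: 14 tert-butyl N-vinylcarbamate; 15 (3-bromopropoxy)(tert-butyl)dimethylsilane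
Product: 16 tert-butyl N-[3-(tert-butyldimethylsilyloxy)propyl]-N-vinylcarbamate
Conditions: NaH, DMF, 0 °C to rt
Reagents that add atoms: none
Why: N-Alkylation (SN2) of the sodium salt of the vinyl carbamate with the primary bromide brings in the N-vinyl group ready-made, before any acid-sensitive step of the main chain.

Step 13
Reactants: 16 silyl ether
Product: 17 tert-butyl N-(3-hydroxypropyl)-N-vinylcarbamate
Conditions: Bu4NF, THF, 0 °C
Reagents that add atoms: none
Why: Fluoride removes the primary tert-butyldimethylsilyl ether, and the enecarbamate is stable to these mildly basic conditions.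

Step 14
Reactants: 17 alcohol
Product: 18 tert-butyl N-(3-oxopropyl)-N-vinylcarbamate
Conditions: Dess–Martin periodinane, NaHCO3, CH2Cl2, 0 °C
Reagents that add atoms: none
Why: Buffered Dess–Martin oxidation gives the β-amino aldehyde without acid that would hydrolyse the enecarbamate, and the aldehyde is used at once.

Step 15
Reactants: 13 silyl enol ether; 18 tert-butyl N-(3-oxopropyl)-N-vinylcarbamate
Product: 20 aldol adduct (C8 side chain CH(OH)CH2CH2N(Boc)CH=CH2 cis to the C16 allyl group; C1/C3 bis-triethylsilyl ether; both C9 epimers), via lithium enolate 19 (not isolated)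
Conditions: MeLi, THF, 0 °C; then 18, −78 °C; AcOH, −78 °C
Reagents that add atoms: none
Why: Cleavage of the silyl enol ether with MeLi gives the regiodefined C7–C8 lithium enolate, whose aldol addition to the aldehyde forms C8–C9; attack should come from the convex face beside the allyl group, C9 forms as both epimers, and both C8 and C9 are flattened again in step 18.

Step 16
Reactants: 20 aldol adduct
Product: 21 nine-membered cyclic enecarbamate (ring C closed, C13=C14 Z; β-hydroxy ketone and both triethylsilyl ethers retained)
Conditions: RuCl2(=CHPh)(PCy3)(H2IMes) (second-generation Grubbs catalyst, 15 mol %), 1,4-benzoquinone (20 mol %), toluene (1 mM), 80 °C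
Reagents that add atoms: none
Why: Metathesis starts at the terminal CH2 of the C16 allyl group, and the new ruthenium alkylidene engages the N-vinyl carbamate in a [2+2]/retro-[2+2] sequence that joins C13 to C14 and sheds ethylene. The closest known reaction is enamide–olefin ring-closing metathesis of N-vinyl carbamates, established for five- to seven-membered enecarbamates; here it closes the nine-membered ring C by a single C13=C14 bond (medium-ring closure, no new stereocentre, the ring allowing only the Z enecarbamate). The step needs ring closure to win over oligomerisation: the two arms should sit cis on the adjacent carbons C8 and C16 of the cis-fused ring B, C16 is quaternary, the carbamate nitrogen is planar, and the run is made at 1 mM. It also needs chemoselectivity, which is given because the substrate holds only these two alkenes, both terminal, while benzoquinone suppresses ruthenium hydride migration of the allyl double bond. C8=C9 is left out on purpose: both C9 epimers can fold into the ring, and the alkene is made afterwards (step 18) with its geometry fixed by ring C.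

Step 17
Reactants: 21 cyclic enecarbamate
Product: 22 triol (C1–OH, C3–OH, C9–OH)
Conditions: HF·pyridine, pyridine, THF, 0 °C to rt
Reagents that add atoms: none
Why: Fluoride cleavage of both triethylsilyl ethers under buffered, non-basic conditions should leave the β-hydroxy ketone (no retro-aldol opening of ring C) and the enecarbamate intact.

Step 18
Reactants: 22 triol
Product: 24 N-Boc 13,14-didehydro derivative of the target (diacetate (E)-enone), via triacetate 23 (not isolated)
Conditions: Ac2O, Et3N, DMAP, CH2Cl2, rt to 40 °C; then DBU, rt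
Reagents that add atoms: acetic anhydride, CC(=O)OC(C)=O
Why: DMAP-catalysed acetylation (Steglich type) esterifies the C1, C3 and C9 hydroxyls, and DBU then removes the C9 acetate by E1cB elimination through the C7 enolate; within ring C the new C8=C9 bond can only be ring-cis, which is the (E) enone with C10 beside C16.

Step 19
Reactants: 24 diacetate enone enecarbamate
Product: 25 N-Boc derivative of the target
Conditions: Et3SiH, CF3CO2H, CH2Cl2, −20 to 0 °C
Reagents that add atoms: none
Why: Ionic hydrogenation: CF3CO2H protonates the electron-rich enecarbamate at C14 and Et3SiH reduces the N-acyliminium ion at C13, while the electron-poor enone is not protonated at carbon and dilute acid at low temperature should spare the Boc group and the tertiary acetate.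

Step 20
Reactants: 25 N-Boc derivative of the target
Product: 26 CNP0120442.1 (target)
Conditions: HCl (4 M in dioxane), 0 °C; aq NaHCO3
Reagents that add atoms: none
Why: Acidolysis of the tert-butyl carbamate with anhydrous HCl (loss of 2-methylpropene and CO2) frees N12, and short exposure at 0 °C is chosen because Boc should cleave faster than the tertiary acetate, deactivated by the acetoxy group at C1, can ionise.

**Compound list**

1 | (R)-mevalonolactone, (4R)-4-hydroxy-4-methyloxan-2-one | C[C@]1(O)CC(=O)OCC1 | starting material
2 | (4R)-4-methyl-4-(triethylsilyloxy)oxan-2-one | C[C@]1(O[Si](CC)(CC)CC)CC(=O)OCC1 | intermediate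
3 | (4R)-4-methyl-4-(triethylsilyloxy)oxan-2-ol (lactol, both anomers) | C[C@]1(O[Si](CC)(CC)CC)CC(O)OCC1 | intermediate
4 | (3S)-3-methyl-3-(triethylsilyloxy)hex-5-en-1-ol | C=CC[C@](C)(O[Si](CC)(CC)CC)CCO | intermediate
5 | (3S)-3-methyl-3-(triethylsilyloxy)hex-5-enal | C=CC[C@](C)(O[Si](CC)(CC)CC)CC=O | intermediate
6 | (5S)-5-methyl-5-(triethylsilyloxy)-1-(trimethylsilyl)oct-7-en-1-yn-3-ol (both C3 epimers) | C=CC[C@](C)(O[Si](CC)(CC)CC)CC(O)C#C[Si](C)(C)C | intermediate
7 | (5S)-5-methyl-5-(triethylsilyloxy)-1-(trimethylsilyl)oct-7-en-1-yn-3-one | C=CC[C@](C)(O[Si](CC)(CC)CC)CC(=O)C#C[Si](C)(C)C | intermediate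
8 | (3S,5S)-5-methyl-5-(triethylsilyloxy)-1-(trimethylsilyl)oct-7-en-1-yn-3-ol | C=CC[C@](C)(O[Si](CC)(CC)CC)C[C@H](O)C#C[Si](C)(C)C | intermediate
9 | (3S,5S)-5-methyl-5-(triethylsilyloxy)oct-7-en-1-yn-3-ol | C=CC[C@](C)(O[Si](CC)(CC)CC)C[C@H](O)C#C | intermediate
10 | (3S,5S)-5-methyl-3,5-bis(triethylsilyloxy)oct-7-en-1-yne | C=CC[C@](C)(O[Si](CC)(CC)CC)C[C@H](O[Si](CC)(CC)CC)C#C | intermediate
11 | hexacarbonyldicobalt complex of the alkyne of 10 (not isolated) | C=CC[C@](C)(O[Si](CC)(CC)CC)C[C@H](O[Si](CC)(CC)CC)C12[Co]3(=C=O)(=C=O)(=C=O)[Co]1(=C=O)(=C=O)(=C=O)[CH]23 | intermediate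
12 | (4S,6S,7aS)-6-methyl-4,6-bis(triethylsilyloxy)-1,4,5,6,7,7a-hexahydro-2H-inden-2-one (ring A–B enone) | CC[Si](CC)(CC)O[C@H]1C[C@@](C)(O[Si](CC)(CC)CC)C[C@H]2CC(=O)C=C21 | intermediate
13 | (3aS,4S,6S,7aS)-3a-allyl-6-methyl-4,6-bis(triethylsilyloxy)-2-(trimethylsilyloxy)-3a,4,5,6,7,7a-hexahydro-1H-indene | CC[Si](CC)(CC)O[C@H]1C[C@@](C)(O[Si](CC)(CC)CC)C[C@H]2CC(O[Si](C)(C)C)=C[C@]21CC=C | intermediate
14 | tert-butyl N-vinylcarbamate | C=CNC(=O)OC(C)(C)C | starting material
15 | (3-bromopropoxy)(tert-butyl)dimethylsilane | BrCCCO[Si](C)(C)C(C)(C)C | starting material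
16 | tert-butyl N-[3-(tert-butyldimethylsilyloxy)propyl]-N-vinylcarbamate | C=CN(CCCO[Si](C)(C)C(C)(C)C)C(=O)OC(C)(C)C | intermediate
17 | tert-butyl N-(3-hydroxypropyl)-N-vinylcarbamate | C=CN(CCCO)C(=O)OC(C)(C)C | intermediate
18 | tert-butyl N-(3-oxopropyl)-N-vinylcarbamate | C=CN(CCC=O)C(=O)OC(C)(C)C | intermediate
19 | C7–C8 lithium enolate of the allylated ring A–B ketone (not isolated) | CC[Si](CC)(CC)O[C@H]1C[C@@](C)(O[Si](CC)(CC)CC)C[C@H]2CC(O[Li])=C[C@]21CC=C | intermediate
20 | aldol adduct: cis-fused ring A–B ketone with C16 allyl, C1 and C3 triethylsilyl ethers and at C8 (cis to allyl) the chain CH(OH)CH2CH2N(Boc)CH=CH2; C9 epimers | CC[Si](CC)(CC)O[C@H]1C[C@@](C)(O[Si](CC)(CC)CC)C[C@H]2CC(=O)[C@H](C(O)CCN(C=C)C(=O)OC(C)(C)C)[C@]21CC=C | intermediate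
21 | ring-closed N-Boc enecarbamate (ring C, C13=C14 Z), C9–OH, C1 and C3 triethylsilyl ethers; C9 epimers | CC[Si](CC)(CC)O[C@H]1C[C@@](C)(O[Si](CC)(CC)CC)C[C@H]2CC(=O)[C@@H]3C(O)CCN(C(=O)OC(C)(C)C)/C=C\C[C@@]321 | intermediate
22 | triol of 21 (C1–OH, C3–OH, C9–OH) | O[C@H]1C[C@@](C)(O)C[C@H]2CC(=O)[C@@H]3C(O)CCN(C(=O)OC(C)(C)C)/C=C\C[C@@]321 | intermediate
23 | triacetate of 22 (not isolated) | CC(=O)O[C@H]1C[C@@](C)(OC(C)=O)C[C@H]2CC(=O)[C@@H]3C(OC(C)=O)CCN(C(=O)OC(C)(C)C)/C=C\C[C@@]321 | intermediate
24 | N-Boc 13,14-didehydro derivative of the target (diacetate, (E)-enone, Z enecarbamate) | CC(=O)O[C@H]1C[C@@](C)(OC(C)=O)C[C@H]2CC(=O)/C3=C/CCN(C(=O)OC(C)(C)C)/C=C\C[C@@]321 | intermediate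
25 | N-Boc derivative of the target | CC(=O)O[C@H]1C[C@@](C)(OC(C)=O)C[C@H]2CC(=O)/C3=C/CCN(C(=O)OC(C)(C)C)CCC[C@@]321 | intermediate
26 | CNP0120442.1 | CC(=O)O[C@H]1C[C@@](C)(OC(C)=O)C[C@H]2CC(=O)/C3=C/CCNCCC[C@@]321 | target

**Step count and risks**

Total step count: 20. Longest linear sequence: 17 steps (steps 1–11 and 15–20); steps 12–14 make the aldehyde arm.

Steps most likely to fail:

Step 16 (ring-closing metathesis). Intermolecular metathesis to dimers and oligomers may outpace closure of a nine-membered ring whose C8–C9 segment is still flexible, or the catalyst may be tied up as a chelated aminocarbene after reacting first at the N-vinyl group. The fallback sets out from 20 and returns at 24; it unveils the enone before ring closure so that a rigid C8=C9 bond holds the nitrogen arm beside C16. HF·pyridine gives the open-chain triol F1. Ac2O/Et3N/DMAP and then DBU give, by way of the open-chain triacetate F2, the diacetate alkylidene ketone as two geometric isomers: the (E)-enone F3 (C10 beside C16) and the (Z)-enone F4 (C10 beside the carbonyl, expected to predominate). They are separated, F4 is returned to the isomer pair by irradiation at 350 nm, and F3 is cyclised with RuCl2(=CHPh)(PCy3)(H2IMes) in dilute toluene to give 24.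

Step 10 (Pauson–Khand). The alkene may insert through the other chair (propargylic silyloxy group axial to avoid the cobalt cluster), so that C5 forms with the wrong configuration, or the 1,7-enyne may cyclise sluggishly while the complex decomposes. The fallback sets out from 10 and returns at 12; it accepts whatever facial course the cycloaddition takes under forcing thermal conditions and corrects C5 afterwards under thermodynamic control. The C5-epimeric enone F5 is equilibrated with DBU in toluene through the extended dienolate (C5–H is the γ-hydrogen of the enone), which should drain it into 12, the isomer with both silyloxy groups equatorial.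

Step 11 (conjugate allylation). The allyl metal may add 1,2 to the carbonyl, or fail to add at the hindered β-carbon C16 next to the C1 silyloxy group. The fallback sets out from 12 and returns at 13; it activates the enone as an electrophile instead of using a nucleophilic organometallic. This is a Hosomi–Sakurai-type addition of allyltributylstannane promoted by Me3SiOSO2CF3 in CH2Cl2 at −78 °C, in which the silyl group ends on the enolate oxygen and 13 forms directly; no compound outside the list is made (F0).

Further compounds
F1 | step 16 | open-chain triol of 20 (C1–OH, C3–OH, C9–OH) | O[C@H]1C[C@@](C)(O)C[C@H]2CC(=O)[C@H](C(O)CCN(C=C)C(=O)OC(C)(C)C)[C@]21CC=C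
F2 | step 16 | open-chain triacetate of F1 (not isolated) | CC(=O)O[C@H]1C[C@@](C)(OC(C)=O)C[C@H]2CC(=O)[C@H](C(OC(C)=O)CCN(C=C)C(=O)OC(C)(C)C)[C@]21CC=C
F3 | step 16 | diacetate (E)-enone with C16 allyl group and N-Boc N-vinyl arm | CC(=O)O[C@H]1C[C@@](C)(OC(C)=O)C[C@H]2CC(=O)/C(=C/CCN(C=C)C(=O)OC(C)(C)C)[C@]21CC=C
F4 | step 16 | diacetate (Z)-enone, geometric isomer of F3 | CC(=O)O[C@H]1C[C@@](C)(OC(C)=O)C[C@H]2CC(=O)/C(=C\CCN(C=C)C(=O)OC(C)(C)C)[C@]21CC=C
F5 | step 10 | C5 epimer of enone 12 | CC[Si](CC)(CC)O[C@H]1C[C@@](C)(O[Si](CC)(CC)CC)C[C@@H]2CC(=O)C=C21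
F0 | step 11 | none | none
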